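**Retrosynthetic overview**
1. Target 21 ⇐ macrocyclic lactone 16 by end-game adjustments only: acylation of O8, C15 CHO → CH2OH, C14 Weinreb amide → CHO.
2. 16 ⇐ acyclic (E)-enedial 14: one indium-mediated allylation closes the ten-membered carbocycle (C6–C7) and the γ-lactone closes in the same flask; C6 and C7 are set here.
3. 14 ⇐ 3-alkylfuran 12: oxidative opening of the furan (key step) unveils C15–C4=C5–C6 in one operation with the ring-cis geometry.
4. 12 ⇐ 10 + methyl 2-(bromomethyl)acrylate (cross-metathesis, C7=C11); 10 ⇐ lactone 8 (Weinreb opening); 8 ⇐ phosphono-lactone 7 + aldehyde 4 (HWE, C1=C10).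
5. 7 ⇐ (S)-vinyloxirane (source of C8) + triethyl phosphonoacetate; 4 ⇐ furan-3-carbaldehyde. Ring order: furan (bought) → temporary butyrolactone (7, 8; opened in step 5) → ten-membered ring → α-methylene lactone.

Assumption: (2S)-2-ethenyloxirane is bought enantiopure; atom labels C1–C15 below are germacrane numbering (lactone O on C6, ester O on C8, CHO = C14, CH2OH = C15).

Step 1
Reactants: 1 furan-3-carbaldehyde; 2 2-(triphenyl-λ5-phosphanylidene)acetaldehyde
Product: 3 (2E)-3-(furan-3-yl)prop-2-enal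
Conditions: toluene, 80 °C
Reagents that add atoms: none
Why: Wittig olefination with the stabilized formyl ylide is E-selective and adds the two carbons that become C2 and C1.

Step 2
Reactants: 3 (2E)-3-(furan-3-yl)prop-2-enal
Product: 4 3-(furan-3-yl)propanal
Conditions: Hantzsch ester (diethyl 2,6-dimethyl-1,4-dihydropyridine-3,5-dicarboxylate, 1.1 equiv), Bn2NH2+ CF3CO2− (10 mol%), THF, rt
Reagents that add atoms: none
Why: Organocatalytic iminium transfer hydrogenation reduces only the conjugated C=C and leaves the furan and the aldehyde untouched.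

Step 3
Reactants: 5 (2S)-2-ethenyloxirane; 6 ethyl 2-(diethoxyphosphoryl)acetate
Product: 7 (5R)-3-(diethoxyphosphoryl)-5-ethenyloxolan-2-one (both C3 epimers)
Conditions: NaH, THF, 0 °C; then 5, 65 °C, sealed tube; 1 M HCl work-up
Reagents that add atoms: none
Why: Epoxide opening by the phosphonoacetate enolate at the unhindered CH2 (SN2) followed by lactonization leaves the stereocentre untouched, so it becomes C8 (R); the C3 epimer mixture is irrelevant because C3 becomes sp2 in step 4.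

Step 4
Reactants: 7 (5R)-3-(diethoxyphosphoryl)-5-ethenyloxolan-2-one; 4 3-(furan-3-yl)propanal
Product: 8 (3E,5R)-5-ethenyl-3-[3-(furan-3-yl)propylidene]oxolan-2-one
Conditions: NaH, THF, 0 °C; then 4, 0 °C → rt; 1 M HCl work-up
Reagents that add atoms: none
Why: Horner–Wadsworth–Emmons olefination of the α-phosphono lactone gives mainly the more stable (E)-alkylidene lactone (chain trans to C=O), which fixes the C1=C10 geometry; the minor Z isomer is removed by chromatography.

Step 5
Reactants: 8 (3E,5R)-5-ethenyl-3-[3-(furan-3-yl)propylidene]oxolan-2-one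
Product: 10 (2E)-2-[(2R)-2-{[tert-butyl(dimethyl)silyl]oxy}but-3-en-1-yl]-5-(furan-3-yl)-N-methoxy-N-methylpent-2-enamide, via hydroxy amide 9 (not isolated)
Conditions: MeNH(OMe)·HCl, i-PrMgCl, THF, −20 °C; then TBSCl, imidazole (cat.), DMF, 0 °C → rt
Reagents that add atoms: N,O-dimethylhydroxylamine hydrochloride (CNOC.Cl); tert-butyl(chloro)dimethylsilane (CC(C)(C)[Si](C)(C)Cl)
Why: Weinreb aminolysis of the lactone by the chloromagnesium amide keeps the alkene geometry, and the magnesium alkoxide is silylated in the same flask because the free γ-hydroxy amide would relactonize.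

Step 6
Reactants: 10 (2E)-2-[(2R)-2-{[tert-butyl(dimethyl)silyl]oxy}but-3-en-1-yl]-5-(furan-3-yl)-N-methoxy-N-methylpent-2-enamide; 11 methyl 2-(bromomethyl)prop-2-enoate
Product: 12 methyl (2Z,4R,6E)-2-(bromomethyl)-4-{[tert-butyl(dimethyl)silyl]oxy}-9-(furan-3-yl)-6-[methoxy(methyl)carbamoyl]nona-2,6-dienoate
Conditions: 11 (5 equiv), second-generation Hoveyda–Grubbs catalyst (10 mol%), CH2Cl2, 40 °C
Reagents that add atoms: none
Why: Olefin cross-metathesis of the only terminal alkene with the 1,1-disubstituted acrylate gives the trisubstituted enoate with the ester trans to C8 (the Z-bromide), as in methacrylate cross-metatheses; the trisubstituted enamide alkene and the furan do not take part.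

Step 7
Reactants: 12 methyl (2Z,4R,6E)-2-(bromomethyl)-4-{[tert-butyl(dimethyl)silyl]oxy}-9-(furan-3-yl)-6-[methoxy(methyl)carbamoyl]nona-2,6-dienoate
Product: 14 methyl (2Z,4R,6E,10E)-2-(bromomethyl)-4-{[tert-butyl(dimethyl)silyl]oxy}-10-formyl-6-[methoxy(methyl)carbamoyl]-12-oxododeca-2,6,10-trienoate, via (Z)-enedial 13 (not isolated)
Conditions: dimethyldioxirane (1.05 equiv), acetone, −78 → 0 °C; then I2 (2 mol%), CH2Cl2, rt
Reagents that add atoms: dimethyldioxirane (CC1(C)OO1)
Why: Oxidative dearomatization: dimethyldioxirane epoxidizes the electron-rich furan (the two other alkenes are electron-poor) and the epoxide opens to the cis-enedial, which iodine equilibrates to the more stable (E)-2-alkylbut-2-enedial, so C15 and C6 are unveiled together and the C4=C5 geometry (C3 cis to C6) is set.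

Step 8
Reactants: 14 methyl (2Z,4R,6E,10E)-2-(bromomethyl)-4-{[tert-butyl(dimethyl)silyl]oxy}-10-formyl-6-[methoxy(methyl)carbamoyl]-12-oxododeca-2,6,10-trienoate
Product: 16 (3aR,4R,6E,10E,11aR)-4-{[tert-butyl(dimethyl)silyl]oxy}-10-formyl-N-methoxy-N-methyl-3-methylidene-2-oxo-2,3,3a,4,5,8,9,11a-octahydrocyclodeca[b]furan-6-carboxamide, via hydroxy ester 15 (not isolated)
Conditions: In powder (2 equiv), THF/H2O 3:1, 0.002 M, rt; then p-TsOH·H2O (cat.), CH2Cl2, rt
Reagents that add atoms: none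
Why: Intramolecular Barbier allylation then lactonization: the allylindium from the (Z)-bromide adds with allyl transposition at C7 through a chair-like transition state to the less hindered formyl group C6 (the C15 formyl sits on the fully substituted C4 and would give a nine-membered ring), syn-selectively (cis-fused lactone, C6/C7) and on the face anti to the allylic silyloxy group (1,3-allylic strain, sets C7 relative to C8), after which the C6 oxygen closes the α-methylene lactone.

Step 9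
Reactants: 16 (3aR,4R,6E,10E,11aR)-4-{[tert-butyl(dimethyl)silyl]oxy}-10-formyl-N-methoxy-N-methyl-3-methylidene-2-oxo-2,3,3a,4,5,8,9,11a-octahydrocyclodeca[b]furan-6-carboxamide
Product: 17 (3aS,4R,6E,10E,11aR)-10-formyl-4-hydroxy-N-methoxy-N-methyl-3-methylidene-2-oxo-2,3,3a,4,5,8,9,11a-octahydrocyclodeca[b]furan-6-carboxamide
Conditions: HF·pyridine, pyridine, THF, 0 °C → rt
Reagents that add atoms: none
Why: Buffered fluoride desilylation removes the silyl ether without touching the enal, the lactone or the Weinreb amide (the 3a descriptor changes only because Si no longer ranks C4 first; no centre is inverted).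

Step 10
Reactants: 17 (3aS,4R,6E,10E,11aR)-10-formyl-4-hydroxy-N-methoxy-N-methyl-3-methylidene-2-oxo-2,3,3a,4,5,8,9,11a-octahydrocyclodeca[b]furan-6-carboxamide; 18 3-methylbutanoic anhydride
Product: 19 (3aS,4R,6E,10E,11aR)-10-formyl-6-[methoxy(methyl)carbamoyl]-3-methylidene-2-oxo-2,3,3a,4,5,8,9,11a-octahydrocyclodeca[b]furan-4-yl 3-methylbutanoate
Conditions: DMAP (cat.), pyridine, CH2Cl2, 0 °C, directly after step 9
Reagents that add atoms: none
Why: DMAP-catalysed acyl transfer esterifies the only hydroxyl group with retention at C8, and is run at once so that the C8 alcohol cannot attack the neighbouring amide or lactone.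

Step 11
Reactants: 19 (3aS,4R,6E,10E,11aR)-10-formyl-6-[methoxy(methyl)carbamoyl]-3-methylidene-2-oxo-2,3,3a,4,5,8,9,11a-octahydrocyclodeca[b]furan-4-yl 3-methylbutanoate
Product: 20 (3aS,4R,6E,10E,11aR)-10-(hydroxymethyl)-6-[methoxy(methyl)carbamoyl]-3-methylidene-2-oxo-2,3,3a,4,5,8,9,11a-octahydrocyclodeca[b]furan-4-yl 3-methylbutanoate
Conditions: NaBH4, CeCl3·7H2O, MeOH, −78 °C
Reagents that add atoms: none
Why: Luche reduction gives 1,2-reduction of the only aldehyde (C15); the Weinreb amide, both esters and the conjugated methylene are not reduced at −78 °C.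

Step 12
Reactants: 20 (3aS,4R,6E,10E,11aR)-10-(hydroxymethyl)-6-[methoxy(methyl)carbamoyl]-3-methylidene-2-oxo-2,3,3a,4,5,8,9,11a-octahydrocyclodeca[b]furan-4-yl 3-methylbutanoate
Product: 21 (3aS,4R,6E,10E,11aR)-6-formyl-10-(hydroxymethyl)-3-methylidene-2-oxo-2,3,3a,4,5,8,9,11a-octahydrocyclodeca[b]furan-4-yl 3-methylbutanoate
Conditions: Cp2Zr(H)Cl (2.5 equiv; 1 equiv is consumed by the free hydroxyl), THF, rt, 20 min; aq. NaHCO3 work-up
Reagents that add atoms: none
Why: Hydrozirconation-type reduction of the Weinreb amide by Cp2Zr(H)Cl stops at the aldehyde stage and is selective for tertiary amides over esters and lactones, releasing the C14 enal as the last operation.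

**Compound list**
1 | furan-3-carbaldehyde | O=Cc1ccoc1 | starting material
2 | 2-(triphenyl-λ5-phosphanylidene)acetaldehyde | O=CC=P(c1ccccc1)(c1ccccc1)c1ccccc1 | starting material
3 | (2E)-3-(furan-3-yl)prop-2-enal | O=C/C=C/c1ccoc1 | intermediate
4 | 3-(furan-3-yl)propanal | O=CCCc1ccoc1 | intermediate
5 | (2S)-2-ethenyloxirane | C=C[C@H]1CO1 | starting material
6 | ethyl 2-(diethoxyphosphoryl)acetate | CCOC(=O)CP(=O)(OCC)OCC | starting material
7 | (5R)-3-(diethoxyphosphoryl)-5-ethenyloxolan-2-one (both C3 epimers) | O=C1O[C@@H](C=C)CC1P(=O)(OCC)OCC | intermediate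
8 | (3E,5R)-5-ethenyl-3-[3-(furan-3-yl)propylidene]oxolan-2-one | O=C1O[C@@H](C=C)C/C1=C\CCc1ccoc1 | intermediate
9 | (2E)-5-(furan-3-yl)-2-[(2R)-2-hydroxybut-3-en-1-yl]-N-methoxy-N-methylpent-2-enamide | CON(C)C(=O)/C(C[C@@H](O)C=C)=C/CCc1ccoc1 | intermediate (not isolated)
10 | (2E)-2-[(2R)-2-{[tert-butyl(dimethyl)silyl]oxy}but-3-en-1-yl]-5-(furan-3-yl)-N-methoxy-N-methylpent-2-enamide | CON(C)C(=O)/C(C[C@@H](O[Si](C)(C)C(C)(C)C)C=C)=C/CCc1ccoc1 | intermediate
11 | methyl 2-(bromomethyl)prop-2-enoate | C=C(CBr)C(=O)OC | starting material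
12 | methyl (2Z,4R,6E)-2-(bromomethyl)-4-{[tert-butyl(dimethyl)silyl]oxy}-9-(furan-3-yl)-6-[methoxy(methyl)carbamoyl]nona-2,6-dienoate | CON(C)C(=O)/C(C[C@@H](O[Si](C)(C)C(C)(C)C)/C=C(\CBr)C(=O)OC)=C/CCc1ccoc1 | intermediate
13 | methyl (2Z,4R,6E,10Z)-2-(bromomethyl)-4-{[tert-butyl(dimethyl)silyl]oxy}-10-formyl-6-[methoxy(methyl)carbamoyl]-12-oxododeca-2,6,10-trienoate | CON(C)C(=O)/C(C[C@@H](O[Si](C)(C)C(C)(C)C)/C=C(\CBr)C(=O)OC)=C/CC/C(C=O)=C/C=O | intermediate (not isolated)
14 | methyl (2Z,4R,6E,10E)-2-(bromomethyl)-4-{[tert-butyl(dimethyl)silyl]oxy}-10-formyl-6-[methoxy(methyl)carbamoyl]-12-oxododeca-2,6,10-trienoate | CON(C)C(=O)/C(C[C@@H](O[Si](C)(C)C(C)(C)C)/C=C(\CBr)C(=O)OC)=C/CC/C(C=O)=C\C=O | intermediate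
15 | methyl 2-[(1R,2R,3E,7E,10R)-10-{[tert-butyl(dimethyl)silyl]oxy}-4-formyl-2-hydroxy-8-[methoxy(methyl)carbamoyl]cyclodeca-3,7-dien-1-yl]prop-2-enoate | C=C(C(=O)OC)[C@@H]1[C@H](O)/C=C(/C=O)CC/C=C(/C(=O)N(C)OC)C[C@H]1O[Si](C)(C)C(C)(C)C | intermediate (not isolated)
16 | (3aR,4R,6E,10E,11aR)-4-{[tert-butyl(dimethyl)silyl]oxy}-10-formyl-N-methoxy-N-methyl-3-methylidene-2-oxo-2,3,3a,4,5,8,9,11a-octahydrocyclodeca[b]furan-6-carboxamide | C=C1C(=O)O[C@@H]2/C=C(/C=O)CC/C=C(/C(=O)N(C)OC)C[C@@H](O[Si](C)(C)C(C)(C)C)[C@H]12 | intermediate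
17 | (3aS,4R,6E,10E,11aR)-10-formyl-4-hydroxy-N-methoxy-N-methyl-3-methylidene-2-oxo-2,3,3a,4,5,8,9,11a-octahydrocyclodeca[b]furan-6-carboxamide | C=C1C(=O)O[C@@H]2/C=C(/C=O)CC/C=C(/C(=O)N(C)OC)C[C@@H](O)[C@H]12 | intermediate
18 | 3-methylbutanoic anhydride | CC(C)CC(=O)OC(=O)CC(C)C | starting material
19 | (3aS,4R,6E,10E,11aR)-10-formyl-6-[methoxy(methyl)carbamoyl]-3-methylidene-2-oxo-2,3,3a,4,5,8,9,11a-octahydrocyclodeca[b]furan-4-yl 3-methylbutanoate | C=C1C(=O)O[C@@H]2/C=C(/C=O)CC/C=C(/C(=O)N(C)OC)C[C@@H](OC(=O)CC(C)C)[C@H]12 | intermediate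
20 | (3aS,4R,6E,10E,11aR)-10-(hydroxymethyl)-6-[methoxy(methyl)carbamoyl]-3-methylidene-2-oxo-2,3,3a,4,5,8,9,11a-octahydrocyclodeca[b]furan-4-yl 3-methylbutanoate | C=C1C(=O)O[C@@H]2/C=C(/CO)CC/C=C(/C(=O)N(C)OC)C[C@@H](OC(=O)CC(C)C)[C@H]12 | intermediate
21 | (3aS,4R,6E,10E,11aR)-6-formyl-10-(hydroxymethyl)-3-methylidene-2-oxo-2,3,3a,4,5,8,9,11a-octahydrocyclodeca[b]furan-4-yl 3-methylbutanoate | C=C1C(=O)O[C@@H]2/C=C(/CO)CC/C=C(/C=O)C[C@@H](OC(=O)CC(C)C)[C@H]12 | target

**Step count and risks**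
Total: 12 steps. Longest linear sequence: 11 steps (steps 1, 2, 4–12); the epoxide branch (steps 3–12) is 10 steps.

The three steps most likely to fail:

Step 6. Cross-metathesis between an allylic silyl ether and a 1,1-disubstituted acrylate can stall or give homodimer. The fallback sets out from 10 and comes back at 12, and builds the bromomethyl enoate by carbonyl chemistry instead of metathesis. The vinyl group of 10 is cleaved (OsO4 cat., NaIO4, 2,6-lutidine, dioxane/H2O) to the α-silyloxy aldehyde F1. A Morita–Baylis–Hillman reaction with methyl acrylate (DABCO) gives the allylic alcohol F2 (both carbinol epimers). Mesylation (MsCl, Et3N) and LiBr then give 12 by SN2′ displacement.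

Step 8 (with step 7 feeding it). The allylindium may attack the C15 formyl group, or close the ring with the wrong C6/C7 or C7/C8 relationship. The fallback sets out from 10 and comes back at 16, and replaces the Barbier reaction by a Lewis-acid allylsilane cyclization. Cross-metathesis of 10 with methyl 2-[(trimethylsilyl)methyl]prop-2-enoate gives the allylsilane F3. Dimethyldioxirane then I2, as in step 7, gives the enedial allylsilane F4. BF3·OEt2 in CH2Cl2 at −78 °C activates the less hindered formyl group for an intramolecular Hosomi–Sakurai allylation through an open, syn-selective transition state, and p-TsOH closes the lactone to 16.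

Step 12. Cp2Zr(H)Cl might also reduce the conjugated methylene lactone. The fallback sets out from 20 and comes back at 21, and masks the methylene group during the reduction. Dimethylamine adds to 20 (THF, rt) to give the amine adduct F5 (both C3 epimers). Cp2Zr(H)Cl reduces its Weinreb amide to the amino aldehyde F6. Methylation with MeI followed by NaHCO3 eliminates the ammonium group and regenerates the methylene lactone, giving 21.

Further compounds
F1 | step 6 | (2E)-2-[(2R)-2-{[tert-butyl(dimethyl)silyl]oxy}-3-oxopropyl]-5-(furan-3-yl)-N-methoxy-N-methylpent-2-enamide | CON(C)C(=O)/C(C[C@@H](O[Si](C)(C)C(C)(C)C)C=O)=C/CCc1ccoc1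
F2 | step 6 | methyl (4R,6E)-4-{[tert-butyl(dimethyl)silyl]oxy}-9-(furan-3-yl)-3-hydroxy-6-[methoxy(methyl)carbamoyl]-2-methylidenenon-6-enoate (both C3 epimers) | CON(C)C(=O)/C(C[C@@H](O[Si](C)(C)C(C)(C)C)C(O)C(=C)C(=O)OC)=C/CCc1ccoc1
F3 | step 8 | methyl (2Z,4R,6E)-4-{[tert-butyl(dimethyl)silyl]oxy}-9-(furan-3-yl)-6-[methoxy(methyl)carbamoyl]-2-[(trimethylsilyl)methyl]nona-2,6-dienoate | CON(C)C(=O)/C(C[C@@H](O[Si](C)(C)C(C)(C)C)/C=C(\C[Si](C)(C)C)C(=O)OC)=C/CCc1ccoc1
F4 | step 8 | methyl (2Z,4R,6E,10E)-4-{[tert-butyl(dimethyl)silyl]oxy}-10-formyl-6-[methoxy(methyl)carbamoyl]-12-oxo-2-[(trimethylsilyl)methyl]dodeca-2,6,10-trienoate | CON(C)C(=O)/C(C[C@@H](O[Si](C)(C)C(C)(C)C)/C=C(\C[Si](C)(C)C)C(=O)OC)=C/CC/C(C=O)=C\C=O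
F5 | step 12 | (3aS,4R,6E,10E,11aR)-3-[(dimethylamino)methyl]-10-(hydroxymethyl)-6-[methoxy(methyl)carbamoyl]-2-oxo-2,3,3a,4,5,8,9,11a-octahydrocyclodeca[b]furan-4-yl 3-methylbutanoate (both C3 epimers) | CN(C)CC1C(=O)O[C@@H]2/C=C(/CO)CC/C=C(/C(=O)N(C)OC)C[C@@H](OC(=O)CC(C)C)[C@H]12
F6 | step 12 | (3aS,4R,6E,10E,11aR)-3-[(dimethylamino)methyl]-6-formyl-10-(hydroxymethyl)-2-oxo-2,3,3a,4,5,8,9,11a-octahydrocyclodeca[b]furan-4-yl 3-methylbutanoate (both C3 epimers) | CN(C)CC1C(=O)O[C@@H]2/C=C(/CO)CC/C=C(/C=O)C[C@@H](OC(=O)CC(C)C)[C@H]12
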